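**Plan**

- Cuts: both lactone C(=O)–O bonds; the C2=N bond of ring A (imine from a δ-amino methyl ketone, the ketone carried as a terminal alkyne); in each half the side-chain bond between chain carbons 3 and 4 (cross-metathesis, then hydrogenation); in ring B the C4–C5 and N1–C6 bonds.
- Enabling feature: ring B (N1, C2–CH3, C3–O, C6–chain) has a bare C4–C5 edge, and C6, C5 and the first three chain carbons map onto a cyclopent-2-enyl group on nitrogen. Ring-rearrangement metathesis of an N-cyclopentenyl N-(pent-4-en-2-yl) sulfonamide therefore makes C4=C5 and leaves a but-3-enyl arm on C6.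
- Forward order: ring B is closed first, its chain is extended and saturated, the acid is esterified with the acyclic ring A precursor, the 26-membered diolide is closed by macrolactonisation, and ring A is closed last (alkyne hydration, Boc removal, imine condensation).
- Stereochemistry: B-C2 from L-alanine; B-C3 by catalyst-controlled transfer hydrogenation of an ynone (2,3-syn); B-C6 by ligand-controlled allylic amination, carried unchanged through the rearrangement; A-C6 from L-pyroglutaminol tosylate; A-C3 by transfer hydrogenation with the mirror-image catalyst.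

Key step: step 8

Remark 1: the (2S,3S) amino alcohol of ring B is the syn (threo) isomer, as required for a cis 2-methyl/3-oxygen pair; chelation-controlled hydride reduction of an N-Boc amino ketone favours the anti isomer, so the carbinol is set by catalyst control.

Remark 2: the (S,S) enantiomer of the DACH-phenyl ligand is assumed to give the (R)-configured N-cyclopentenyl carbon, as the usual model for cyclic allylic carbonates predicts; if the sense were opposite, the (R,R) ligand would be taken.

**Route**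

Step 1
Reactants: 1 tert-butyl N-[(2S)-1-[methoxy(methyl)amino]-1-oxopropan-2-yl]carbamate
Product: 2 tert-butyl N-[(2S)-3-oxo-5-(trimethylsilyl)pent-4-yn-2-yl]carbamate
Conditions: Me3SiC≡CH, n-BuLi, THF, −78 °C; then 1, −78 → −20 °C; aq. NH4Cl
Reagents that add atoms: trimethylsilylacetylene, C#C[Si](C)(C)C
Why: Weinreb ketone synthesis, in which the lithium acetylide adds once because the chelated tetrahedral adduct survives until the quench, and prior deprotonation of the carbamate N–H shields the α-stereocentre from enolisation.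

Step 2
Reactants: 2 tert-butyl N-[(2S)-3-oxo-5-(trimethylsilyl)pent-4-yn-2-yl]carbamate
Product: 3 tert-butyl N-[(2S,3S)-3-hydroxy-5-(trimethylsilyl)pent-4-yn-2-yl]carbamate
Conditions: Ru[(R,R)-TsDPEN](p-cymene) (preformed 16-electron amido complex, 3 mol%), i-PrOH, rt
Reagents that add atoms: none
Why: Noyori-type asymmetric transfer hydrogenation of an alkynyl ketone, where the catalyst and not the substrate fixes the hydride face, so the (R,R)-diamine complex should give the (3S) carbinol (the 2,3-syn amino alcohol) under conditions too mild to epimerise C2.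

Step 3
Reactants: 3 tert-butyl N-[(2S,3S)-3-hydroxy-5-(trimethylsilyl)pent-4-yn-2-yl]carbamate
Product: 5 tert-butyl N-[(2S,3S)-3-hydroxypent-4-en-2-yl]carbamate, via terminal alkyne 4 (not isolated)
Conditions: K2CO3 (cat.), MeOH, rt; then Pd/CaCO3 poisoned with Pb(OAc)2 (Lindlar catalyst), quinoline, H2 (1 atm), rt
Reagents that add atoms: none
Why: Methanolysis of the alkynylsilane followed by Lindlar semihydrogenation, which stops at the alkene on the lead-poisoned palladium surface and involves neither stereocentre.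

Step 4
Reactants: 5 tert-butyl N-[(2S,3S)-3-hydroxypent-4-en-2-yl]carbamate
Product: 7 N-[(2S,3S)-3-hydroxypent-4-en-2-yl]-2-nitrobenzenesulfonamide, via amino alcohol hydrochloride 6 (not isolated)
Conditions: HCl (4 M in dioxane), 0 °C → rt, evaporate; then 2-nitrobenzenesulfonyl chloride, Et3N, CH2Cl2, 0 °C
Reagents that add atoms: 2-nitrobenzenesulfonyl chloride, O=S(=O)(Cl)c1ccccc1[N+](=O)[O-]
Why: Acidolysis of the tert-butyl carbamate and chemoselective N-sulfonylation of the amine (far more nucleophilic than the secondary alcohol) give the acidic N–H needed for allylic amination, with the nitro group introduced only after the organolithium step.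

Step 5
Reactants: 7 N-[(2S,3S)-3-hydroxypent-4-en-2-yl]-2-nitrobenzenesulfonamide
Product: 8 N-[(2S,3S)-3-(tert-butyldimethylsilyloxy)pent-4-en-2-yl]-2-nitrobenzenesulfonamide
Conditions: TBSCl, imidazole, DMF, rt
Reagents that add atoms: tert-butyldimethylsilyl chloride, CC(C)(C)[Si](C)(C)Cl
Why: Imidazole-promoted silylation of the secondary allylic alcohol, which blocks O-allylation in step 7 and ruthenium-hydride isomerisation of the allylic alcohol in step 8.

Step 6
Reactants: 9 cyclopent-2-en-1-ol (racemic)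
Product: 10 cyclopent-2-en-1-yl methyl carbonate (racemic)
Conditions: ClCO2Me, pyridine, CH2Cl2, 0 °C
Reagents that add atoms: methyl chloroformate, COC(=O)Cl
Why: O-Acylation with the chloroformate gives an allylic carbonate, a leaving group that ionises readily on zerovalent palladium and releases its own base (methoxide).

Step 7
Reactants: 8 N-[(2S,3S)-3-(tert-butyldimethylsilyloxy)pent-4-en-2-yl]-2-nitrobenzenesulfonamide; 10 cyclopent-2-en-1-yl methyl carbonate
Product: 11 N-[(1R)-cyclopent-2-en-1-yl]-N-[(2S,3S)-3-(tert-butyldimethylsilyloxy)pent-4-en-2-yl]-2-nitrobenzenesulfonamide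
Conditions: Pd2(dba)3·CHCl3 (2.5 mol%), (1S,2S)-N,N'-bis[2-(diphenylphosphino)benzoyl]cyclohexane-1,2-diamine ((S,S)-DACH-phenyl Trost ligand, 7.5 mol%), CH2Cl2, rt
Reagents that add atoms: none
Why: Tsuji–Trost asymmetric allylic amination run as a dynamic kinetic asymmetric transformation, in which both enantiomers of 10 ionise to the same meso π-allyl palladium complex and the ligand pocket directs the sulfonamide anion to one allyl terminus, setting the (R)-configured N–C bond under ligand control.

Step 8
Reactants: 11 N-[(1R)-cyclopent-2-en-1-yl]-N-[(2S,3S)-3-(tert-butyldimethylsilyloxy)pent-4-en-2-yl]-2-nitrobenzenesulfonamide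
Product: 12 (2S,3S,6R)-6-(but-3-en-1-yl)-3-(tert-butyldimethylsilyloxy)-2-methyl-1-(2-nitrophenylsulfonyl)-1,2,3,6-tetrahydropyridine
Conditions: second-generation Grubbs catalyst RuCl2(=CHPh)(H2IMes)(PCy3) (5 mol%), ethylene (1 atm), CH2Cl2 (5 mM), 40 °C
Reagents that add atoms: none
Why: A ruthenium methylidene opens the strained cyclopentene by [2+2] cycloaddition and cycloreversion, and the alkylidene left on the former alkene carbon next to the N-bearing carbon closes onto the vinyl group of the pentenyl arm, so ring-opening and ring-closing metathesis run as one relay and the molecule isomerises without loss of atoms. The closest known reaction type is the ring-rearrangement metathesis of N-homoallyl cycloalk-2-enyl sulfonamides to 6-substituted 1,2,3,6-tetrahydropyridines. Ring B closes by ring-closing metathesis that forms C4=C5 in a six-membered ring; the alternative closures would only return the cyclopentene or give a nine-membered ring. No stereocentre is created, since C2 and C3 come from the pentenyl arm and C6 is the allylic cyclopentenyl carbon, whose bonds to N and H are never broken. The step needs six-ring closure to win over oligomerisation and over return to the carbocycle, which relief of cyclopentene strain, the turn imposed by the tertiary sulfonamide, high dilution and ethylene (which keeps the catalyst as the methylidene and caps open chain ends) should secure.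

Step 9
Reactants: 12 (2S,3S,6R)-6-(but-3-en-1-yl)-3-(tert-butyldimethylsilyloxy)-2-methyl-1-(2-nitrophenylsulfonyl)-1,2,3,6-tetrahydropyridine; 13 methyl hex-5-enoate
Product: 14 methyl 8-[(2R,5S,6S)-5-(tert-butyldimethylsilyloxy)-6-methyl-1-(2-nitrophenylsulfonyl)-1,2,5,6-tetrahydropyridin-2-yl]oct-5-enoate (E/Z mixture)
Conditions: second-generation Grubbs catalyst RuCl2(=CHPh)(H2IMes)(PCy3) (5 mol%), 13 (4 equiv), CH2Cl2, 40 °C
Reagents that add atoms: none
Why: Olefin cross-metathesis between two unhindered terminal alkenes, driven by loss of ethylene and an excess of the ester partner, while the endocyclic alkene of the unstrained six-membered ring is not engaged and the alkene geometry is of no consequence.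

Step 10
Reactants: 14 methyl 8-[(2R,5S,6S)-5-(tert-butyldimethylsilyloxy)-6-methyl-1-(2-nitrophenylsulfonyl)-1,2,5,6-tetrahydropyridin-2-yl]oct-5-enoate
Product: 15 methyl 8-[(2R,5S,6S)-5-(tert-butyldimethylsilyloxy)-6-methyl-1,2,5,6-tetrahydropyridin-2-yl]oct-5-enoate
Conditions: PhSH, K2CO3, MeCN, rt
Reagents that add atoms: none
Why: Thiolate-mediated cleavage of the 2-nitrobenzenesulfonamide by nucleophilic aromatic substitution through a Meisenheimer adduct with loss of SO2, placed before the hydrogenation because the nitro group would not survive it.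

Step 11
Reactants: 15 methyl 8-[(2R,5S,6S)-5-(tert-butyldimethylsilyloxy)-6-methyl-1,2,5,6-tetrahydropyridin-2-yl]oct-5-enoate
Product: 17 tert-butyl (2S,3S,6R)-3-(tert-butyldimethylsilyloxy)-6-(8-methoxy-8-oxooctyl)-2-methylpiperidine-1-carboxylate, via N-Boc tetrahydropyridine 16 (not isolated)
Conditions: Boc2O, Et3N, MeOH, 50 °C; then Pd/C (10%), H2 (1 atm), rt
Reagents that add atoms: di-tert-butyl dicarbonate, CC(C)(C)OC(=O)OC(=O)OC(C)(C)C
Why: Carbamate formation on the secondary amine followed by heterogeneous catalytic hydrogenation of both C=C bonds, which creates no stereocentre (all reduced carbons become CH2) and leaves the silyl ether, ester and carbamate intact.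

Step 12
Reactants: 17 tert-butyl (2S,3S,6R)-3-(tert-butyldimethylsilyloxy)-6-(8-methoxy-8-oxooctyl)-2-methylpiperidine-1-carboxylate
Product: 18 8-[(2R,5S,6S)-1-(tert-butoxycarbonyl)-5-(tert-butyldimethylsilyloxy)-6-methylpiperidin-2-yl]octanoic acid
Conditions: LiOH·H2O, THF/MeOH/H2O, rt; then cold dilute HCl to pH 4
Reagents that add atoms: lithium hydroxide, [Li+].[OH-]
Why: Saponification of the unhindered methyl ester, to which the silyl ether and tert-butyl carbamate are stable, as they are to the brief cold mildly acidic work-up.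

Step 13
Reactants: 19 hex-5-enoic acid
Product: 20 2-(trimethylsilyl)ethyl hex-5-enoate
Conditions: Me3SiCH2CH2OH, EDC·HCl, DMAP (cat.), CH2Cl2, rt
Reagents that add atoms: 2-(trimethylsilyl)ethanol, C[Si](C)(C)CCO
Why: Steglich-type carbodiimide esterification gives a fluoride-labile ester, so that the ring A carboxyl can later be freed without touching the ester that joins the two halves.

Step 14
Reactants: 21 [(2S)-5-oxopyrrolidin-2-yl]methyl 4-methylbenzenesulfonate
Product: 22 (5R)-5-(but-3-en-1-yl)pyrrolidin-2-one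
Conditions: allylMgBr (3 equiv), CuI (10 mol%), THF, −30 → 0 °C; then 1 M HCl
Reagents that add atoms: allylmagnesium bromide, C=CC[Mg]Br
Why: Copper-catalysed sp3–sp3 coupling of the Grignard reagent with the primary tosylate (after the lactam N–H has consumed one equivalent), which leaves the L-glutamate-derived stereocentre untouched because substitution occurs at the neighbouring CH2; this centre becomes C6 of ring A.

Step 15
Reactants: 22 (5R)-5-(but-3-en-1-yl)pyrrolidin-2-one; 20 2-(trimethylsilyl)ethyl hex-5-enoate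
Product: 23 2-(trimethylsilyl)ethyl 8-[(2R)-5-oxopyrrolidin-2-yl]oct-5-enoate (E/Z mixture)
Conditions: second-generation Grubbs catalyst RuCl2(=CHPh)(H2IMes)(PCy3) (5 mol%), 20 (3 equiv), CH2Cl2, 40 °C
Reagents that add atoms: none
Why: Olefin cross-metathesis of two terminal alkenes driven by loss of ethylene, with the secondary lactam tolerated by the ruthenium carbene.

Step 16
Reactants: 23 2-(trimethylsilyl)ethyl 8-[(2R)-5-oxopyrrolidin-2-yl]oct-5-enoate
Product: 24 2-(trimethylsilyl)ethyl 8-[(2R)-5-oxopyrrolidin-2-yl]octanoate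
Conditions: H2 (1 atm), Pd/C (10%), EtOAc, rt
Reagents that add atoms: none
Why: Heterogeneous catalytic hydrogenation of the disubstituted alkene, done at this stage because no alkyne is yet present.

Step 17
Reactants: 24 2-(trimethylsilyl)ethyl 8-[(2R)-5-oxopyrrolidin-2-yl]octanoate
Product: 25 tert-butyl (2R)-5-oxo-2-{8-oxo-8-[2-(trimethylsilyl)ethoxy]octyl}pyrrolidine-1-carboxylate
Conditions: Boc2O, DMAP, Et3N, MeCN, rt
Reagents that add atoms: di-tert-butyl dicarbonate, CC(C)(C)OC(=O)OC(=O)OC(C)(C)C
Why: DMAP-catalysed N-acylation turns the lactam into an imide-like electrophile for the ring opening and installs the nitrogen protecting group of the ring A half.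

Step 18
Reactants: 25 tert-butyl (2R)-5-oxo-2-{8-oxo-8-[2-(trimethylsilyl)ethoxy]octyl}pyrrolidine-1-carboxylate
Product: 26 2-(trimethylsilyl)ethyl (9R)-9-[(tert-butoxycarbonyl)amino]-12-oxo-14-(trimethylsilyl)tetradec-13-ynoate
Conditions: Me3SiC≡CH, n-BuLi, THF, −78 °C; then 25, −78 °C; aq. NH4Cl
Reagents that add atoms: trimethylsilylacetylene, C#C[Si](C)(C)C
Why: Nucleophilic ring opening of an N-acyl lactam, in which the acetylide attacks the activated ring carbonyl at −78 °C in preference to the ester and the adduct collapses to the ynone with the carbamate anion as leaving group, which also prevents a second addition.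

Step 19
Reactants: 26 2-(trimethylsilyl)ethyl (9R)-9-[(tert-butoxycarbonyl)amino]-12-oxo-14-(trimethylsilyl)tetradec-13-ynoate
Product: 27 2-(trimethylsilyl)ethyl (9R,12S)-9-[(tert-butoxycarbonyl)amino]-12-hydroxy-14-(trimethylsilyl)tetradec-13-ynoate
Conditions: Ru[(S,S)-TsDPEN](p-cymene) (preformed 16-electron amido complex, 3 mol%), i-PrOH, rt
Reagents that add atoms: none
Why: Noyori-type asymmetric transfer hydrogenation of an alkynyl ketone, in which the (S,S)-diamine complex should give the (S)-propargylic alcohol (C3 of ring A) by catalyst control, the remote C9 centre having no influence.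

Step 20
Reactants: 18 8-[(2R,5S,6S)-1-(tert-butoxycarbonyl)-5-(tert-butyldimethylsilyloxy)-6-methylpiperidin-2-yl]octanoic acid; 27 2-(trimethylsilyl)ethyl (9R,12S)-9-[(tert-butoxycarbonyl)amino]-12-hydroxy-14-(trimethylsilyl)tetradec-13-ynoate
Product: 28 2-(trimethylsilyl)ethyl (9R,12S)-9-[(tert-butoxycarbonyl)amino]-12-({8-[(2R,5S,6S)-1-(tert-butoxycarbonyl)-5-(tert-butyldimethylsilyloxy)-6-methylpiperidin-2-yl]octanoyl}oxy)-14-(trimethylsilyl)tetradec-13-ynoate
Conditions: EDC·HCl, DMAP, CH2Cl2, 0 °C → rt
Reagents that add atoms: none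
Why: Steglich esterification of the unhindered chain acid with the propargylic alcohol, an acyl transfer to oxygen that retains the carbinol configuration while the silylated ring B hydroxyl and the esterified ring A carboxyl cannot compete.

Step 21
Reactants: 28 2-(trimethylsilyl)ethyl (9R,12S)-9-[(tert-butoxycarbonyl)amino]-12-({8-[(2R,5S,6S)-1-(tert-butoxycarbonyl)-5-(tert-butyldimethylsilyloxy)-6-methylpiperidin-2-yl]octanoyl}oxy)-14-(trimethylsilyl)tetradec-13-ynoate
Product: 29 (9R,12S)-9-[(tert-butoxycarbonyl)amino]-12-({8-[(2R,5S,6S)-1-(tert-butoxycarbonyl)-5-hydroxy-6-methylpiperidin-2-yl]octanoyl}oxy)tetradec-13-ynoic acid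
Conditions: Bu4NF (6 equiv), THF, 0 °C → rt; aq. NH4Cl
Reagents that add atoms: none
Why: Fluoride-induced cleavage of three silicon groups in one operation (the secondary silyl ether, the 2-(trimethylsilyl)ethyl ester by β-elimination to ethylene, and the alkynylsilane), while the silicon-free ester that joins the halves and both carbamates should remain.

Step 22
Reactants: 29 (9R,12S)-9-[(tert-butoxycarbonyl)amino]-12-({8-[(2R,5S,6S)-1-(tert-butoxycarbonyl)-5-hydroxy-6-methylpiperidin-2-yl]octanoyl}oxy)tetradec-13-ynoic acid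
Product: 31 26-membered diolide formed from 29 by lactonisation of its carboxyl onto the ring B C3 hydroxyl (N-Boc ring B of configuration 2S,3S,6R; ring A still open as (R)-CH(NHBoc) and (S)-CH(C≡CH)–O-acyl), via mixed anhydride 30 (not isolated)
Conditions: 2,4,6-Cl3C6H2COCl, Et3N, THF, rt; then slow addition to DMAP, toluene (1 mM), 80 °C
Reagents that add atoms: none
Why: Yamaguchi macrolactonisation, in which the mixed anhydride acylates DMAP and the ring B hydroxyl closes the 26-membered ring under high dilution with retention at the carbinol carbon, the carbamate N–H groups being too weakly nucleophilic to interfere.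

Step 23
Reactants: 31 26-membered diolide bearing the ethynyl carbinol ester
Product: 32 26-membered diolide in which the ethynyl group of 31 has become an acetyl group (α-acyloxy methyl ketone; both nitrogens still Boc-protected)
Conditions: Ph3PAuNTf2 (5 mol%), 1,4-dioxane/H2O (10:1), rt
Reagents that add atoms: water, O
Why: Gold-catalysed Markovnikov hydration of a terminal propargylic ester, in which π-activation of the alkyne, 5-exo-dig participation of the ester carbonyl and hydrolysis of the dioxolenium intermediate should give the α-acyloxy methyl ketone with the C–O stereocentre untouched.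

Step 24
Reactants: 32 26-membered diolide bearing the α-acyloxy methyl ketone
Product: 34 target CNP0304114.1: 26-membered diolide with ring B as the (2S,3S,6R)-2-methylpiperidine and ring A as the (3S,6R)-2-methyl-3,4,5,6-tetrahydropyridine, via amino ketone 33 (not isolated)
Conditions: CF3CO2H/CH2Cl2 (1:4), 0 °C → rt; then aq. NaHCO3, rt
Reagents that add atoms: none
Why: Acidolysis of both tert-butyl carbamates followed, on neutralisation, by spontaneous six-membered condensation of the primary amine with the δ-ketone (imine formation) to close ring A, while the secondary ring B amine cannot form a neutral imine and stays free.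

**Compound list**

1 | tert-butyl N-[(2S)-1-[methoxy(methyl)amino]-1-oxopropan-2-yl]carbamate | C[C@H](NC(=O)OC(C)(C)C)C(=O)N(C)OC | starting material
2 | tert-butyl N-[(2S)-3-oxo-5-(trimethylsilyl)pent-4-yn-2-yl]carbamate | C[C@H](NC(=O)OC(C)(C)C)C(=O)C#C[Si](C)(C)C | intermediate
3 | tert-butyl N-[(2S,3S)-3-hydroxy-5-(trimethylsilyl)pent-4-yn-2-yl]carbamate | C[C@H](NC(=O)OC(C)(C)C)[C@@H](O)C#C[Si](C)(C)C | intermediate
4 | tert-butyl N-[(2S,3S)-3-hydroxypent-4-yn-2-yl]carbamate | C[C@H](NC(=O)OC(C)(C)C)[C@@H](O)C#C | intermediate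
5 | tert-butyl N-[(2S,3S)-3-hydroxypent-4-en-2-yl]carbamate | C[C@H](NC(=O)OC(C)(C)C)[C@@H](O)C=C | intermediate
6 | (2S,3S)-2-aminopent-4-en-3-ol hydrochloride | C[C@H](N)[C@@H](O)C=C.Cl | intermediate
7 | N-[(2S,3S)-3-hydroxypent-4-en-2-yl]-2-nitrobenzenesulfonamide | C[C@H](NS(=O)(=O)c1ccccc1[N+](=O)[O-])[C@@H](O)C=C | intermediate
8 | N-[(2S,3S)-3-(tert-butyldimethylsilyloxy)pent-4-en-2-yl]-2-nitrobenzenesulfonamide | C[C@H](NS(=O)(=O)c1ccccc1[N+](=O)[O-])[C@@H](O[Si](C)(C)C(C)(C)C)C=C | intermediate
9 | cyclopent-2-en-1-ol (racemic) | OC1C=CCC1 | starting material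
10 | cyclopent-2-en-1-yl methyl carbonate (racemic) | COC(=O)OC1C=CCC1 | intermediate
11 | N-[(1R)-cyclopent-2-en-1-yl]-N-[(2S,3S)-3-(tert-butyldimethylsilyloxy)pent-4-en-2-yl]-2-nitrobenzenesulfonamide | C=C[C@H](O[Si](C)(C)C(C)(C)C)[C@H](C)N([C@H]1C=CCC1)S(=O)(=O)c1ccccc1[N+](=O)[O-] | intermediate
12 | (2S,3S,6R)-6-(but-3-en-1-yl)-3-(tert-butyldimethylsilyloxy)-2-methyl-1-(2-nitrophenylsulfonyl)-1,2,3,6-tetrahydropyridine | CC(C)(C)[Si](C)(C)O[C@H]1C=C[C@@H](CCC=C)N(S(=O)(=O)c2ccccc2[N+](=O)[O-])[C@H]1C | intermediate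
13 | methyl hex-5-enoate | C=CCCCC(=O)OC | starting material
14 | methyl 8-[(2R,5S,6S)-5-(tert-butyldimethylsilyloxy)-6-methyl-1-(2-nitrophenylsulfonyl)-1,2,5,6-tetrahydropyridin-2-yl]oct-5-enoate (E/Z) | CC(C)(C)[Si](C)(C)O[C@H]1C=C[C@@H](CCC=CCCCC(=O)OC)N(S(=O)(=O)c2ccccc2[N+](=O)[O-])[C@H]1C | intermediate
15 | methyl 8-[(2R,5S,6S)-5-(tert-butyldimethylsilyloxy)-6-methyl-1,2,5,6-tetrahydropyridin-2-yl]oct-5-enoate (E/Z) | CC(C)(C)[Si](C)(C)O[C@H]1C=C[C@@H](CCC=CCCCC(=O)OC)N[C@H]1C | intermediate
16 | tert-butyl (2S,3S,6R)-3-(tert-butyldimethylsilyloxy)-6-(8-methoxy-8-oxooct-3-en-1-yl)-2-methyl-3,6-dihydro-2H-pyridine-1-carboxylate (E/Z) | CC(C)(C)[Si](C)(C)O[C@H]1C=C[C@@H](CCC=CCCCC(=O)OC)N(C(=O)OC(C)(C)C)[C@H]1C | intermediate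
17 | tert-butyl (2S,3S,6R)-3-(tert-butyldimethylsilyloxy)-6-(8-methoxy-8-oxooctyl)-2-methylpiperidine-1-carboxylate | CC(C)(C)[Si](C)(C)O[C@H]1CC[C@@H](CCCCCCCC(=O)OC)N(C(=O)OC(C)(C)C)[C@H]1C | intermediate
18 | 8-[(2R,5S,6S)-1-(tert-butoxycarbonyl)-5-(tert-butyldimethylsilyloxy)-6-methylpiperidin-2-yl]octanoic acid | CC(C)(C)[Si](C)(C)O[C@H]1CC[C@@H](CCCCCCCC(=O)O)N(C(=O)OC(C)(C)C)[C@H]1C | intermediate
19 | hex-5-enoic acid | C=CCCCC(=O)O | starting material
20 | 2-(trimethylsilyl)ethyl hex-5-enoate | C=CCCCC(=O)OCC[Si](C)(C)C | intermediate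
21 | [(2S)-5-oxopyrrolidin-2-yl]methyl 4-methylbenzenesulfonate | O=C1CC[C@@H](COS(=O)(=O)c2ccc(C)cc2)N1 | starting material
22 | (5R)-5-(but-3-en-1-yl)pyrrolidin-2-one | O=C1CC[C@@H](CCC=C)N1 | intermediate
23 | 2-(trimethylsilyl)ethyl 8-[(2R)-5-oxopyrrolidin-2-yl]oct-5-enoate (E/Z) | O=C1CC[C@@H](CCC=CCCCC(=O)OCC[Si](C)(C)C)N1 | intermediate
24 | 2-(trimethylsilyl)ethyl 8-[(2R)-5-oxopyrrolidin-2-yl]octanoate | O=C1CC[C@@H](CCCCCCCC(=O)OCC[Si](C)(C)C)N1 | intermediate
25 | tert-butyl (2R)-5-oxo-2-{8-oxo-8-[2-(trimethylsilyl)ethoxy]octyl}pyrrolidine-1-carboxylate | O=C1CC[C@@H](CCCCCCCC(=O)OCC[Si](C)(C)C)N1C(=O)OC(C)(C)C | intermediate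
26 | 2-(trimethylsilyl)ethyl (9R)-9-[(tert-butoxycarbonyl)amino]-12-oxo-14-(trimethylsilyl)tetradec-13-ynoate | C[Si](C)(C)C#CC(=O)CC[C@H](NC(=O)OC(C)(C)C)CCCCCCCC(=O)OCC[Si](C)(C)C | intermediate
27 | 2-(trimethylsilyl)ethyl (9R,12S)-9-[(tert-butoxycarbonyl)amino]-12-hydroxy-14-(trimethylsilyl)tetradec-13-ynoate | C[Si](C)(C)C#C[C@@H](O)CC[C@H](NC(=O)OC(C)(C)C)CCCCCCCC(=O)OCC[Si](C)(C)C | intermediate
28 | 2-(trimethylsilyl)ethyl (9R,12S)-9-[(tert-butoxycarbonyl)amino]-12-({8-[(2R,5S,6S)-1-(tert-butoxycarbonyl)-5-(tert-butyldimethylsilyloxy)-6-methylpiperidin-2-yl]octanoyl}oxy)-14-(trimethylsilyl)tetradec-13-ynoate | CC(C)(C)[Si](C)(C)O[C@H]1CC[C@@H](CCCCCCCC(=O)O[C@H](C#C[Si](C)(C)C)CC[C@H](NC(=O)OC(C)(C)C)CCCCCCCC(=O)OCC[Si](C)(C)C)N(C(=O)OC(C)(C)C)[C@H]1C | intermediate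
29 | (9R,12S)-9-[(tert-butoxycarbonyl)amino]-12-({8-[(2R,5S,6S)-1-(tert-butoxycarbonyl)-5-hydroxy-6-methylpiperidin-2-yl]octanoyl}oxy)tetradec-13-ynoic acid | O[C@H]1CC[C@@H](CCCCCCCC(=O)O[C@H](C#C)CC[C@H](NC(=O)OC(C)(C)C)CCCCCCCC(=O)O)N(C(=O)OC(C)(C)C)[C@H]1C | intermediate
30 | mixed anhydride of 29 with 2,4,6-trichlorobenzoic acid | O[C@H]1CC[C@@H](CCCCCCCC(=O)O[C@H](C#C)CC[C@H](NC(=O)OC(C)(C)C)CCCCCCCC(=O)OC(=O)c2c(Cl)cc(Cl)cc2Cl)N(C(=O)OC(C)(C)C)[C@H]1C | intermediate
31 | 26-membered diolide: lactone of 29 onto the ring B C3 hydroxyl; N-Boc ring B (2S,3S,6R); open ring A with (R)-CH(NHBoc) and (S)-CH(C≡CH)–O-acyl | O1[C@H]2CC[C@@H](CCCCCCCC(=O)O[C@H](C#C)CC[C@H](NC(=O)OC(C)(C)C)CCCCCCCC1=O)N(C(=O)OC(C)(C)C)[C@H]2C | intermediate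
32 | 26-membered diolide: 31 with the ethynyl group converted to acetyl (α-acyloxy methyl ketone) | O1[C@H]2CC[C@@H](CCCCCCCC(=O)O[C@H](C(C)=O)CC[C@H](NC(=O)OC(C)(C)C)CCCCCCCC1=O)N(C(=O)OC(C)(C)C)[C@H]2C | intermediate
33 | 26-membered diolide amino ketone: 32 without both Boc groups (formed as its bis-trifluoroacetate) | O1[C@H]2CC[C@@H](CCCCCCCC(=O)O[C@H](C(C)=O)CC[C@H](N)CCCCCCCC1=O)N[C@H]2C | intermediate
34 | CNP0304114.1: 26-membered diolide; ring B (2S,3S,6R)-2-methylpiperidine; ring A (3S,6R)-2-methyl-3,4,5,6-tetrahydropyridine | CC1=N[C@@H]2CCCCCCCC(=O)O[C@H]3CC[C@@H](CCCCCCCC(=O)O[C@H]1CC2)N[C@H]3C | target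

**Count and risks**

Total step count: 24. Longest linear sequence: 16 steps (from 1 through steps 1–5, 7–12 and 20–24 to 34).

Most likely to fail:

1. Step 7. The sulfonamide nitrogen carries a branched carbon flanked by a silyl ether, so attack on the π-allyl palladium complex may be slow, and the resident stereocentres may erode the ligand-controlled choice of allyl terminus. Fallback, setting out from 5: TBSOTf and 2,6-lutidine, then methanol, silylate the hydroxyl and cleave the carbamate through its silyl ester to give the primary amine (2S,3S)-3-(tert-butyldimethylsilyloxy)pent-4-en-2-amine F1. This smaller, neutral nucleophile is allylated by 10 under the same Pd2(dba)3/ligand system to the secondary amine (2S,3S)-3-(tert-butyldimethylsilyloxy)-N-[(1R)-cyclopent-2-en-1-yl]pent-4-en-2-amine F2. Sulfonylation with 2-nitrobenzenesulfonyl chloride (Et3N, DMAP, CH2Cl2, 40 °C) rejoins the route at 11.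

2. Step 8. Loading of the carbene and ring closure at the vinyl group may be retarded by the adjacent silyl ether, so that ring-opened material oligomerises instead of closing ring B. Fallback, setting out from 11: Bu4NF in THF removes the silyl group to give the free allylic alcohol N-[(1R)-cyclopent-2-en-1-yl]-N-[(2S,3S)-3-hydroxypent-4-en-2-yl]-2-nitrobenzenesulfonamide F3. A free allylic hydroxyl speeds up metathesis at the neighbouring alkene, and the same catalyst under ethylene should rearrange F3 to (2S,3S,6R)-6-(but-3-en-1-yl)-2-methyl-1-(2-nitrophenylsulfonyl)-1,2,3,6-tetrahydropyridin-3-ol F4. Silylation (TBSCl, imidazole, DMF) comes back to the route at 12.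

3. Step 23. The cationic gold catalyst may be diverted by the carbamate N–H or may trigger acyloxy migration or carbamate loss instead of clean Markovnikov hydration. Fallback, setting out from 31: both Boc groups are removed first (CF3CO2H/CH2Cl2, then NaHCO3) to give the 26-membered diolide amino alkyne F5. Intramolecular Markovnikov hydroamination of its 5-alkynylamine unit (NaAuCl4 cat., MeCN, 80 °C; 6-exo-dig addition, then enamine-to-imine tautomerisation) closes ring A and arrives directly at 34.

**Further compounds**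

F1 | step 7 | (2S,3S)-3-(tert-butyldimethylsilyloxy)pent-4-en-2-amine | C[C@H](N)[C@@H](O[Si](C)(C)C(C)(C)C)C=C
F2 | step 7 | (2S,3S)-3-(tert-butyldimethylsilyloxy)-N-[(1R)-cyclopent-2-en-1-yl]pent-4-en-2-amine | C=C[C@H](O[Si](C)(C)C(C)(C)C)[C@H](C)N[C@H]1C=CCC1
F3 | step 8 | N-[(1R)-cyclopent-2-en-1-yl]-N-[(2S,3S)-3-hydroxypent-4-en-2-yl]-2-nitrobenzenesulfonamide | C=C[C@H](O)[C@H](C)N([C@H]1C=CCC1)S(=O)(=O)c1ccccc1[N+](=O)[O-]
F4 | step 8 | (2S,3S,6R)-6-(but-3-en-1-yl)-2-methyl-1-(2-nitrophenylsulfonyl)-1,2,3,6-tetrahydropyridin-3-ol | O[C@H]1C=C[C@@H](CCC=C)N(S(=O)(=O)c2ccccc2[N+](=O)[O-])[C@H]1C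
F5 | step 23 | 26-membered diolide amino alkyne (31 without both Boc groups) | O1[C@H]2CC[C@@H](CCCCCCCC(=O)O[C@H](C#C)CC[C@H](N)CCCCCCCC1=O)N[C@H]2C
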